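## Retrosynthetic overview

- The target is reached from its cis diol (C3–OH and CH2OH free, phenol as MOM ether, acetyl as dioxolane) by primary acetylation, C3 angeloylation and acid hydrolysis. The CH2OH carbon comes from a Stille coupling of the 2-iodoalkene, which comes from the alkenyl boronate.
- The alkenyl boronate is disconnected at C2–C3 to an aryl allenyl ether with an ortho aldehyde plus B2pin2. One copper-catalysed borylative cyclisation forms this bond, closes the dihydrofuran ring (the only ring formed; the benzene ring is bought) and sets C2 and C3.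
- Feature used: C2 carries O1, the C3 carbinol carbon and a 1,1-disubstituted vinyl group. The C2–C3 bond therefore joins an oxygen-bearing allylic carbon, whose allyl unit is substituted at its central carbon, to a former aldehyde carbon ortho to O1 on the benzene ring.
- The allenyl ether aldehyde comes from 5-bromo-2,4-dihydroxybenzaldehyde: MOM on the para hydroxyl, Br to masked acetyl (Stille, then dioxolane from the enol ether), propargylation of the ortho hydroxyl, base isomerisation. The aldehyde is present throughout, so no organolithium meets a propargyl or allenyl ether.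

Key step: step 5

Remark: both enantiomers of Ph-BPE are purchasable; the hand that delivers the (2R,3R) product of the key step is fixed once the first product is assigned.
Remark: 5-bromo-2,4-dihydroxybenzaldehyde is taken as purchasable.
Remark: the allenyl ether and all 3-oxygenated dihydrobenzofurans are purified on triethylamine-deactivated silica, because the electron-rich benzylic C3–O bond ionises easily.

## Route

Step 1
Reactants: 1 5-bromo-2,4-dihydroxybenzaldehyde
Product: 2 5-bromo-2-hydroxy-4-(methoxymethoxy)benzaldehyde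
Conditions: MOMCl (1.05 equiv), i-Pr2NEt, CH2Cl2, 0 °C
Reagents that add atoms: chloromethyl methyl ether, COCCl
Why: Williamson-type O-alkylation: the hydroxyl para to the aldehyde is the more acidic one and is not held in the hydrogen bond that ties the ortho hydroxyl to the carbonyl, so one equivalent of MOMCl should go to O4 only.

Step 2
Reactants: 2 5-bromo-2-hydroxy-4-(methoxymethoxy)benzaldehyde; 3 tributyl(1-ethoxyvinyl)stannane
Product: 5 2-hydroxy-4-(methoxymethoxy)-5-(2-methyl-1,3-dioxolan-2-yl)benzaldehyde, via 1-ethoxyvinyl arene 4 (not isolated)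
Conditions: PdCl2(PPh3)2 (5 mol %), toluene, 100 °C; then HOCH2CH2OH, PPTS (cat.), 4 Å MS, THF, rt
Reagents that add atoms: tributyl(1-ethoxyvinyl)stannane 3, CCCC[Sn](CCCC)(CCCC)C(=C)OCC; ethylene glycol, OCCO
Why: Stille coupling of the aryl bromide with the α-ethoxyvinyl stannane, followed by acid-catalysed addition of the diol to the enol ether and closure to the dioxolane (the chemistry by which 2-methoxypropene gives acetonides), which needs only PPTS at room temperature, so the aryl MOM ether and the hydrogen-bonded salicylaldehyde should be left alone.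

Step 3
Reactants: 5 2-hydroxy-4-(methoxymethoxy)-5-(2-methyl-1,3-dioxolan-2-yl)benzaldehyde; 6 propargyl bromide
Product: 7 4-(methoxymethoxy)-5-(2-methyl-1,3-dioxolan-2-yl)-2-(prop-2-yn-1-yloxy)benzaldehyde
Conditions: K2CO3, DMF, rt
Reagents that add atoms: propargyl bromide 6, C#CCBr
Why: Williamson ether synthesis: K2CO3 in DMF is basic enough to alkylate the chelated ortho phenol with the reactive propargylic bromide, and nothing else in 5 is electrophilic or acidic under these conditions.

Step 4
Reactants: 7 4-(methoxymethoxy)-5-(2-methyl-1,3-dioxolan-2-yl)-2-(prop-2-yn-1-yloxy)benzaldehyde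
Product: 8 4-(methoxymethoxy)-5-(2-methyl-1,3-dioxolan-2-yl)-2-(propa-1,2-dien-1-yloxy)benzaldehyde
Conditions: KOtBu (0.3 equiv), THF/t-BuOH, rt
Reagents that add atoms: none
Why: Base-mediated propargyl-to-allenyl prototropic isomerisation of an aryl propargyl ether, run with substoichiometric KOtBu and stopped before the 1-propynyl ether appears; the aldehyde has no α-hydrogen and the ketone is masked, so no aldol pathway is open.

Step 5
Reactants: 8 4-(methoxymethoxy)-5-(2-methyl-1,3-dioxolan-2-yl)-2-(propa-1,2-dien-1-yloxy)benzaldehyde; 9 bis(pinacolato)diboron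
Product: 12 (2R,3R)-6-(methoxymethoxy)-5-(2-methyl-1,3-dioxolan-2-yl)-2-[1-(4,4,5,5-tetramethyl-1,3,2-dioxaborolan-2-yl)ethenyl]-2,3-dihydro-1-benzofuran-3-ol, via allylcopper 10 (not isolated), via pinacolboryl ether 11 (not isolated)
Conditions: CuCl (5 mol %), Ph-BPE (6 mol %; ligand enantiomer chosen for the 2R,3R product), NaOtBu (10 mol %), B2pin2 (1.05 equiv), THF, 0 °C to rt; aq. NH4Cl work-up
Reagents that add atoms: bis(pinacolato)diboron 9, CC1(C)OB(OC1(C)C)B2OC(C)(C)C(C)(C)O2
Why: Proposed new method: CuCl, NaOtBu and the bisphosphine give a ligated Cu–Bpin that adds across the terminal C=C of the allenyl ether (boron to the central carbon, copper to CH2) to give allylcopper 10, whose oxygen-bearing γ-carbon attacks the ortho aldehyde through a six-membered cyclic transition state, and B2pin2 then takes the copper alkoxide to boryl ether 11 and regenerates Cu–Bpin. The closest known reaction type is the copper–bisphosphine-catalysed enantioselective three-component coupling of monosubstituted allenes, B2pin2 and aldehydes to 2-boryl homoallylic alcohols; closing a ring onto an aldehyde tethered through the allenyl ether oxygen is the untested part. The dihydrofuran ring (O1–C2–C3–C3a–C7a) closes by 5-exo-trig attack on the carbonyl as the C2–C3 bond forms. C2 and C3 are set together: they should come out cis because the O1–C2–C3–C3a torsion of the nearly planar benzo-fused ring is small, so the six-membered array Cu–CH2–C(B)=C2···C3=O can only close with the borylvinyl carbon and the carbonyl oxygen on the same face, and the absolute sense is controlled by the chiral bisphosphine on copper, which selects the aldehyde face. The step needs borylcupration of the allene to outrun 1,2-addition of Cu–Bpin to the aldehyde and five-membered to beat seven-membered closure; the electron-rich (para-alkoxy) aldehyde and the phosphine ligand favour the first, and copper resting on the primary CH2 terminus, from which γ-attack can only give the five-membered ring, secures the second.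

Step 6
Reactants: 12 (2R,3R)-6-(methoxymethoxy)-5-(2-methyl-1,3-dioxolan-2-yl)-2-[1-(4,4,5,5-tetramethyl-1,3,2-dioxaborolan-2-yl)ethenyl]-2,3-dihydro-1-benzofuran-3-ol
Product: 13 (2S,3R)-2-(1-iodoethenyl)-6-(methoxymethoxy)-5-(2-methyl-1,3-dioxolan-2-yl)-2,3-dihydro-1-benzofuran-3-ol (cis, same spatial arrangement as 12)
Conditions: NaOH (3 M aq.), THF, 0 °C; then I2 in THF, 0 °C; Na2S2O3 quench
Reagents that add atoms: iodine, II
Why: Iododeboronation of an alkenyl boronate: hydroxide forms the borate, iodine attacks the boron-bearing carbon and the β-borato cation loses boron, which should give the 2-iodoalkene without touching C2 or C3 (the C2 descriptor becomes S only because the iodovinyl carbon now outranks C3).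

Step 7
Reactants: 13 (2S,3R)-2-(1-iodoethenyl)-6-(methoxymethoxy)-5-(2-methyl-1,3-dioxolan-2-yl)-2,3-dihydro-1-benzofuran-3-ol; 14 (tributylstannyl)methanol
Product: 15 (2R,3R)-2-(3-hydroxyprop-1-en-2-yl)-6-(methoxymethoxy)-5-(2-methyl-1,3-dioxolan-2-yl)-2,3-dihydro-1-benzofuran-3-ol
Conditions: Pd(PPh3)4 (5 mol %), 1,4-dioxane, 80 °C
Reagents that add atoms: (tributylstannyl)methanol 14, CCCC[Sn](CCCC)(CCCC)CO
Why: Stille coupling of the alkenyl iodide with (tributylstannyl)methanol, a known way to put a hydroxymethyl group on an sp2 carbon under neutral conditions that the free alcohol, the acetals and both stereocentres tolerate.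

Step 8
Reactants: 15 (2R,3R)-2-(3-hydroxyprop-1-en-2-yl)-6-(methoxymethoxy)-5-(2-methyl-1,3-dioxolan-2-yl)-2,3-dihydro-1-benzofuran-3-ol
Product: 16 2-[(2R,3R)-3-hydroxy-6-(methoxymethoxy)-5-(2-methyl-1,3-dioxolan-2-yl)-2,3-dihydro-1-benzofuran-2-yl]prop-2-en-1-yl acetate
Conditions: AcCl (1.05 equiv), 2,4,6-collidine, CH2Cl2, −78 °C
Reagents that add atoms: acetyl chloride, CC(Cl)=O
Why: Selective acylation: acetyl chloride with the hindered base collidine at low temperature acylates the primary allylic hydroxyl much faster than the secondary benzylic hydroxyl, which is cis to the C2 side chain.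

Step 9
Reactants: 16 2-[(2R,3R)-3-hydroxy-6-(methoxymethoxy)-5-(2-methyl-1,3-dioxolan-2-yl)-2,3-dihydro-1-benzofuran-2-yl]prop-2-en-1-yl acetate; 17 angelic acid
Product: 19 (2R,3R)-2-[3-(acetyloxy)prop-1-en-2-yl]-6-(methoxymethoxy)-5-(2-methyl-1,3-dioxolan-2-yl)-2,3-dihydro-1-benzofuran-3-yl (2Z)-2-methylbut-2-enoate, via mixed anhydride 18 (not isolated)
Conditions: 17, 2,4,6-Cl3C6H2COCl, Et3N, toluene, rt; then 16, toluene, 80 °C
Reagents that add atoms: angelic acid 17, C/C=C(/C)C(=O)O
Why: Yamaguchi esterification through the preformed mixed anhydride, heated without a nucleophilic catalyst, which is the usual way to acylate a hindered secondary alcohol with angelic acid while keeping the Z double bond from isomerising to the tiglate; C3 reacts at oxygen, so its configuration is retained.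

Step 10
Reactants: 19 (2R,3R)-2-[3-(acetyloxy)prop-1-en-2-yl]-6-(methoxymethoxy)-5-(2-methyl-1,3-dioxolan-2-yl)-2,3-dihydro-1-benzofuran-3-yl (2Z)-2-methylbut-2-enoate
Product: 21 (2R,3R)-5-acetyl-2-[3-(acetyloxy)prop-1-en-2-yl]-6-hydroxy-2,3-dihydro-1-benzofuran-3-yl (2Z)-2-methylbut-2-enoate, via MOM ketone 20 (not isolated)
Conditions: HCl (1 M aq.), THF, 0 °C to rt
Reagents that add atoms: water, O
Why: Acid-catalysed acetal hydrolysis in two stages in one flask: the dioxolane of the electron-rich aryl ketone should open first, and the MOM ether, then ortho to the acetyl group, follows, while the two esters and the configuration at C2 and C3 should survive dilute acid at or below room temperature.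

## Compound list

1 | 5-bromo-2,4-dihydroxybenzaldehyde | O=Cc1cc(Br)c(O)cc1O | starting material
2 | 5-bromo-2-hydroxy-4-(methoxymethoxy)benzaldehyde | O=Cc1cc(Br)c(OCOC)cc1O | intermediate
3 | tributyl(1-ethoxyvinyl)stannane | CCCC[Sn](CCCC)(CCCC)C(=C)OCC | starting material
4 | 5-(1-ethoxyethenyl)-2-hydroxy-4-(methoxymethoxy)benzaldehyde | C=C(OCC)c1cc(C=O)c(O)cc1OCOC | intermediate (not isolated)
5 | 2-hydroxy-4-(methoxymethoxy)-5-(2-methyl-1,3-dioxolan-2-yl)benzaldehyde | CC1(OCCO1)c1cc(C=O)c(O)cc1OCOC | intermediate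
6 | propargyl bromide | C#CCBr | starting material
7 | 4-(methoxymethoxy)-5-(2-methyl-1,3-dioxolan-2-yl)-2-(prop-2-yn-1-yloxy)benzaldehyde | C#CCOc1cc(OCOC)c(C2(C)OCCO2)cc1C=O | intermediate
8 | 4-(methoxymethoxy)-5-(2-methyl-1,3-dioxolan-2-yl)-2-(propa-1,2-dien-1-yloxy)benzaldehyde | C=C=COc1cc(OCOC)c(C2(C)OCCO2)cc1C=O | intermediate
9 | bis(pinacolato)diboron | CC1(C)OB(OC1(C)C)B2OC(C)(C)C(C)(C)O2 | starting material
10 | 2-boryl-3-aryloxy allylcopper from borylcupration of 8 (Ph-BPE on copper not drawn, alkene geometry open) | [Cu]CC(B1OC(C)(C)C(C)(C)O1)=COc1cc(OCOC)c(C2(C)OCCO2)cc1C=O | intermediate (not isolated)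
11 | (2R,3R)-3-[(pinacolboryl)oxy] derivative of 12 | C=C(B3OC(C)(C)C(C)(C)O3)[C@H]1Oc2cc(OCOC)c(C4(C)OCCO4)cc2[C@H]1OB5OC(C)(C)C(C)(C)O5 | intermediate (not isolated)
12 | (2R,3R)-6-(methoxymethoxy)-5-(2-methyl-1,3-dioxolan-2-yl)-2-[1-(4,4,5,5-tetramethyl-1,3,2-dioxaborolan-2-yl)ethenyl]-2,3-dihydro-1-benzofuran-3-ol | C=C(B3OC(C)(C)C(C)(C)O3)[C@H]1Oc2cc(OCOC)c(C4(C)OCCO4)cc2[C@H]1O | intermediate
13 | (2S,3R)-2-(1-iodoethenyl)-6-(methoxymethoxy)-5-(2-methyl-1,3-dioxolan-2-yl)-2,3-dihydro-1-benzofuran-3-ol | C=C(I)[C@H]1Oc2cc(OCOC)c(C3(C)OCCO3)cc2[C@H]1O | intermediate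
14 | (tributylstannyl)methanol | CCCC[Sn](CCCC)(CCCC)CO | starting material
15 | (2R,3R)-2-(3-hydroxyprop-1-en-2-yl)-6-(methoxymethoxy)-5-(2-methyl-1,3-dioxolan-2-yl)-2,3-dihydro-1-benzofuran-3-ol | C=C(CO)[C@H]1Oc2cc(OCOC)c(C3(C)OCCO3)cc2[C@H]1O | intermediate
16 | 2-[(2R,3R)-3-hydroxy-6-(methoxymethoxy)-5-(2-methyl-1,3-dioxolan-2-yl)-2,3-dihydro-1-benzofuran-2-yl]prop-2-en-1-yl acetate | C=C(COC(C)=O)[C@H]1Oc2cc(OCOC)c(C3(C)OCCO3)cc2[C@H]1O | intermediate
17 | angelic acid, (2Z)-2-methylbut-2-enoic acid | C/C=C(/C)C(=O)O | starting material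
18 | (2Z)-2-methylbut-2-enoic 2,4,6-trichlorobenzoic anhydride | C/C=C(/C)C(=O)OC(=O)c1c(Cl)cc(Cl)cc1Cl | intermediate (not isolated)
19 | (2R,3R)-2-[3-(acetyloxy)prop-1-en-2-yl]-6-(methoxymethoxy)-5-(2-methyl-1,3-dioxolan-2-yl)-2,3-dihydro-1-benzofuran-3-yl (2Z)-2-methylbut-2-enoate | C=C(COC(C)=O)[C@H]1Oc2cc(OCOC)c(C3(C)OCCO3)cc2[C@H]1OC(=O)/C(C)=C\C | intermediate
20 | (2R,3R)-5-acetyl-2-[3-(acetyloxy)prop-1-en-2-yl]-6-(methoxymethoxy)-2,3-dihydro-1-benzofuran-3-yl (2Z)-2-methylbut-2-enoate | C=C(COC(C)=O)[C@H]1Oc2cc(OCOC)c(C(C)=O)cc2[C@H]1OC(=O)/C(C)=C\C | intermediate (not isolated)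
21 | (2R,3R)-5-acetyl-2-[3-(acetyloxy)prop-1-en-2-yl]-6-hydroxy-2,3-dihydro-1-benzofuran-3-yl (2Z)-2-methylbut-2-enoate | C=C(COC(C)=O)[C@H]1Oc2cc(O)c(C(C)=O)cc2[C@H]1OC(=O)/C(C)=C\C | target

## Step count and risks

Total step count: 10. Longest linear sequence: 10 steps (1 to 21).

**Step 5 (key step, new method).** Three processes could defeat it:
- 1,2-addition of Cu–Bpin to the aldehyde may outrun borylcupration of the allene.
- An open transition state may erode the cis selectivity or the enantioselectivity.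
- A second Cu–Bpin addition to the vinyl boronate of the product, followed by β-aryloxy elimination, may open the ring again.

The fallback sets out from 8 and uses the known palladium-catalysed distannylative cyclisation of allenyl aldehydes. With Bu3SnSnBu3 and [Pd(C3H5)Cl]2 in THF at rt, the allene takes up both tin groups and the allylic tin unit adds to the aldehyde, which should give the racemic cis tin alkoxide F1. Aqueous work-up gives the racemic cis 2-(1-tributylstannylethenyl) alcohol F2. Iododestannylation (I2, CH2Cl2, 0 °C) gives the racemic cis iodide F3. Preparative HPLC on a chiral stationary phase removes the (2R,3S) enantiomer F4, and the route is rejoined at 13.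

**Step 10.** Acid may ionise the benzylic C3–O bond before the MOM ether is gone, with loss of angelic acid, elimination to the benzofuran or epimerisation at C3. The risk is highest while the ring still carries the dioxolane. The fallback sets out from 16 and changes the order and the mechanism of unmasking:
- PPTS in wet acetone at rt removes only the dioxolane and gives the keto alcohol F5.
- Angeloylation with 18 as in step 9 gives 20, now isolated, on a ring deactivated by the acetyl group.
- TMSOTf and 2,2'-bipyridyl in CH2Cl2 at 0 °C convert the aryl MOM ether into the aryl trimethylsilyl ether F6 without Brønsted acid.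
- Water on work-up hydrolyses F6, and the route is rejoined at 21.

**Step 9.** The angeloyl unit may isomerise to the tiglate during acyl transfer, or acylation of the hindered cis alcohol may be so slow that elimination at C3 competes. The fallback sets out from 16 and builds the Z alkene after the ester bond is made. Esterification with 2-[bis(2,2,2-trifluoroethoxy)phosphoryl]propanoic acid (EDC, DMAP, CH2Cl2) gives the phosphonate ester F7. Still–Gennari olefination (KHMDS, 18-crown-6, THF, −78 °C, acetaldehyde) should then give the Z-trisubstituted enoate, and the route is rejoined at 19.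

## Further compounds

F1 | step 5 | racemic cis tributyltin alkoxide of F2 (both enantiomers written) | C=C([Sn](CCCC)(CCCC)CCCC)[C@H]1Oc2cc(OCOC)c(C3(C)OCCO3)cc2[C@H]1O[Sn](CCCC)(CCCC)CCCC.C=C([Sn](CCCC)(CCCC)CCCC)[C@@H]1Oc2cc(OCOC)c(C3(C)OCCO3)cc2[C@@H]1O[Sn](CCCC)(CCCC)CCCC
F2 | step 5 | racemic cis 6-(methoxymethoxy)-5-(2-methyl-1,3-dioxolan-2-yl)-2-[1-(tributylstannyl)ethenyl]-2,3-dihydro-1-benzofuran-3-ol (both enantiomers written) | C=C([Sn](CCCC)(CCCC)CCCC)[C@H]1Oc2cc(OCOC)c(C3(C)OCCO3)cc2[C@H]1O.C=C([Sn](CCCC)(CCCC)CCCC)[C@@H]1Oc2cc(OCOC)c(C3(C)OCCO3)cc2[C@@H]1O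
F3 | step 5 | racemic cis 2-(1-iodoethenyl)-6-(methoxymethoxy)-5-(2-methyl-1,3-dioxolan-2-yl)-2,3-dihydro-1-benzofuran-3-ol (both enantiomers written) | C=C(I)[C@H]1Oc2cc(OCOC)c(C3(C)OCCO3)cc2[C@H]1O.C=C(I)[C@@H]1Oc2cc(OCOC)c(C3(C)OCCO3)cc2[C@@H]1O
F4 | step 5 | (2R,3S)-2-(1-iodoethenyl)-6-(methoxymethoxy)-5-(2-methyl-1,3-dioxolan-2-yl)-2,3-dihydro-1-benzofuran-3-ol, the enantiomer of 13 removed in the resolution | C=C(I)[C@@H]1Oc2cc(OCOC)c(C3(C)OCCO3)cc2[C@@H]1O
F5 | step 10 | 2-[(2R,3R)-5-acetyl-3-hydroxy-6-(methoxymethoxy)-2,3-dihydro-1-benzofuran-2-yl]prop-2-en-1-yl acetate | C=C(COC(C)=O)[C@H]1Oc2cc(OCOC)c(C(C)=O)cc2[C@H]1O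
F6 | step 10 | (2R,3R)-5-acetyl-2-[3-(acetyloxy)prop-1-en-2-yl]-6-[(trimethylsilyl)oxy]-2,3-dihydro-1-benzofuran-3-yl (2Z)-2-methylbut-2-enoate | C=C(COC(C)=O)[C@H]1Oc2cc(O[Si](C)(C)C)c(C(C)=O)cc2[C@H]1OC(=O)/C(C)=C\C
F7 | step 9 | (2R,3R)-2-[3-(acetyloxy)prop-1-en-2-yl]-6-(methoxymethoxy)-5-(2-methyl-1,3-dioxolan-2-yl)-2,3-dihydro-1-benzofuran-3-yl 2-[bis(2,2,2-trifluoroethoxy)phosphoryl]propanoate (mixture of epimers at the phosphonate-bearing carbon) | C=C(COC(C)=O)[C@H]1Oc2cc(OCOC)c(C3(C)OCCO3)cc2[C@H]1OC(=O)C(C)P(=O)(OCC(F)(F)F)OCC(F)(F)F
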